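Ring A is the benzo ring, ring B the furan and ring C the 2-aryl group. Retrosynthesis first adjusts C3 (CHO from CO2Me) and frees the two ring C phenols, then removes ring A in one stroke by cutting C7a–C7, C7–C6, C5–C4 and C4–C3a.
Enabling feature: around ring A, the order C4–OH, C5–prenyl, C6–OMe, C7–H matches the order ketene C=O, alkyne C–prenyl, alkyne C–OMe, ketene CH. The shared C3a=C7a bond is the C4=C5 bond of a furan whose C4 still carries hydrogen.
The furan partner is cut at C2–C1' (C–H arylation) and at the C5–acetyl bond (Friedel–Crafts). The ynol ether is cut at its propargylic C–C bond (acetylide alkylation).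
Forward order: ring B is bought and acetylated, and ring C is bought, protected and joined to it. The acetyl group then becomes a diazo ketone, and ring A is the only ring that is built.
Stereochemistry: the target has no stereocentre and its one side-chain alkene ends in two methyl groups, so only regiochemistry matters. It comes from the polarity of the ynol ether and from the single free CH next to the ketene-bearing furan carbon.

Key step: step 6

Remark: the trifluoroacetylated ketone of step 4 is carried on as the crude extract, so acylation and diazo transfer are counted as one step.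

Step 1
Reactants: 1 4-bromoresorcinol (4-bromobenzene-1,3-diol)
Product: 2 1-bromo-2,4-bis(methoxymethoxy)benzene
Conditions: NaH (2.5 equiv), MOMCl (2.5 equiv), DMF, 0 °C → rt
Reagents that add atoms: chloromethyl methyl ether (MOMCl), COCCl
Why: Double Williamson-type O-alkylation of the sodium phenoxides with MOMCl is standard for resorcinols, and the resulting acetals tolerate the palladium catalysis, amide base, light and hydride used later.

Step 2
Reactants: 3 methyl furan-3-carboxylate; 4 acetic anhydride
Product: 5 methyl 5-acetylfuran-3-carboxylate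
Conditions: BF3·OEt2 (0.3 equiv), neat 4 (3 equiv), 0 → 60 °C
Reagents that add atoms: none
Why: Friedel–Crafts acetylation of a furan goes to an α-carbon, here C5 because attack at C2 would place positive charge on the ester-bearing C3, and acetylating before ring C is attached avoids competition from the electron-rich resorcinol ring and keeps the Lewis acid away from MOM ethers.

Step 3
Reactants: 2 1-bromo-2,4-bis(methoxymethoxy)benzene; 5 methyl 5-acetylfuran-3-carboxylate
Product: 6 methyl 5-acetyl-2-[2,4-bis(methoxymethoxy)phenyl]furan-3-carboxylate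
Conditions: PdCl(C3H5)(dppb) (2 mol %), KOAc (2 equiv), DMA, 130 °C
Reagents that add atoms: none
Why: Palladium-catalysed direct C–H arylation by acetate-assisted concerted metalation–deprotonation is known to functionalise 3-furoates at C2, which in 5 is the only α-C–H left and the most acidic one (flanked by the ring oxygen and the ester), while KOAc is too weak a base to enolise the methyl ketone.

Step 4
Reactants: 6 methyl 5-acetyl-2-[2,4-bis(methoxymethoxy)phenyl]furan-3-carboxylate
Product: 8 methyl 2-[2,4-bis(methoxymethoxy)phenyl]-5-(2-diazoacetyl)furan-3-carboxylate, via trifluoroacetyl ketone 7 (not isolated)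
Conditions: LiN(SiMe3)2, THF, −78 °C; CF3CO2CH2CF3; then MsN3, Et3N, H2O, MeCN, rt
Reagents that add atoms: methanesulfonyl azide, CS(=O)(=O)N=[N+]=[N-]; 2,2,2-trifluoroethyl trifluoroacetate, FC(F)(F)COC(=O)C(F)(F)F (its CF3CO group is held only in 7 and leaves again on the way to 8)
Why: Detrifluoroacetylative diazo transfer (Danheiser variant of the Regitz reaction): the kinetic lithium enolate of the methyl ketone is trifluoroacetylated to 7, whose activated methylene accepts N2 from MsN3 and sheds the CF3CO group, and the furan ester has no α-hydrogen and is left alone at −78 °C.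

Step 5
Reactants: 9 chloroacetaldehyde dimethyl acetal (2-chloro-1,1-dimethoxyethane); 10 prenyl bromide (1-bromo-3-methylbut-2-ene)
Product: 12 1-methoxy-5-methylhex-4-en-1-yne, via lithium methoxyacetylide 11 (not isolated)
Conditions: LiNEt2 (3.0 equiv), THF, 0 °C; then 10 (0.9 equiv), DMPU, −78 °C → rt
Reagents that add atoms: none
Why: Lithium diethylamide strips MeOH and HCl from 9 and deprotonates the resulting methoxyacetylene, acetylide 11 then displaces bromide at the primary carbon of 10 (SN2 alkylation of an alkoxyacetylide), and with no amide base left over the doubly activated CH2 of the skipped enyne should not isomerise.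

Step 6
Reactants: 8 methyl 2-[2,4-bis(methoxymethoxy)phenyl]-5-(2-diazoacetyl)furan-3-carboxylate; 12 1-methoxy-5-methylhex-4-en-1-yne
Product: 17 methyl 2-[2,4-bis(methoxymethoxy)phenyl]-4-hydroxy-6-methoxy-5-(3-methylbut-2-enyl)benzofuran-3-carboxylate, via furylketene 13 (not isolated), via cyclobutenone 14 (not isolated), via dienylketene 15 (not isolated), via cyclohexadienone 16 (not isolated)
Conditions: 12 (2 equiv), ClCH2CH2Cl, hν (254 nm, low-pressure Hg lamps, quartz), 25 °C; then 80 °C
Reagents that add atoms: none
Why: Irradiation drives loss of N2 from 8 with 1,2-shift of the furyl group (photo-Wolff rearrangement, which makes C7a–C7), and ketene 13 is taken up by 12 in a polarity-matched [2+2] cycloaddition in which the electron-rich alkyne carbon carrying the prenyl chain attacks the ketene carbonyl carbon (C5–C4) and the methoxy-bearing carbon bonds to the ketene CH (C7–C6), giving 14. Light or the 80 °C hold then opens 14 by reversible four-electron conrotatory cleavage of its C(=O)–CH bond, and only the isomer 15 with the furyl group cis to the ketene is drained, because it closes ring A by six-electron disrotatory electrocyclization of the ketene carbon onto furan C4 (C4–C3a), after which enolization of 16 restores aromaticity and delivers the phenol. The closest known reaction type is the Danheiser benzannulation in its diazo ketone version, which is established for heteroaryl diazomethyl ketones with alkoxy- and siloxyalkynes. No stereocentre survives, since the sp3 carbons of 14 and 16 are erased by ring opening and by tautomerization. Regiocontrol is needed twice and the substrates supply it: the oxygen lone pair of MeO–C≡C fixes the orientation of the cycloaddition (OMe ends at C6, prenyl at C5 next to the new OH), and the ketene-bearing furan carbon has only one carbon neighbour, C4–H, so there is a single site of closure. Chemoselectivity for the alkyne over the trisubstituted alkene and over the product phenol rests on the much higher ketenophilicity of the ynol ether and on its use in excess, and a methyl ynol ether cannot lose an alkene by retro-ene reaction at 80 °C.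

Step 7
Reactants: 17 methyl 2-[2,4-bis(methoxymethoxy)phenyl]-4-hydroxy-6-methoxy-5-(3-methylbut-2-enyl)benzofuran-3-carboxylate
Product: 18 2-[2,4-bis(methoxymethoxy)phenyl]-3-(hydroxymethyl)-6-methoxy-5-(3-methylbut-2-enyl)benzofuran-4-ol
Conditions: i-Bu2AlH (4 equiv), CH2Cl2, −78 → 0 °C; aq potassium sodium tartrate
Reagents that add atoms: none
Why: Standard i-Bu2AlH reduction of an aromatic ester to the primary alcohol, in which one equivalent is spent on the C4 phenol, the excess reduces the neighbouring ester, and MOM ethers, aryl methyl ether and prenyl alkene are inert to the reagent.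

Step 8
Reactants: 18 2-[2,4-bis(methoxymethoxy)phenyl]-3-(hydroxymethyl)-6-methoxy-5-(3-methylbut-2-enyl)benzofuran-4-ol
Product: 19 2-[2,4-bis(methoxymethoxy)phenyl]-4-hydroxy-6-methoxy-5-(3-methylbut-2-enyl)benzofuran-3-carbaldehyde
Conditions: activated MnO2 (excess), CH2Cl2, rt
Reagents that add atoms: none
Why: MnO2 oxidises benzylic and heterobenzylic alcohols selectively under neutral conditions and stops at the aldehyde, here a vinylogous formate further stabilised by a hydrogen bond from the C4 hydroxyl, so the ionisable alcohol 18 never meets acid.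

Step 9
Reactants: 19 2-[2,4-bis(methoxymethoxy)phenyl]-4-hydroxy-6-methoxy-5-(3-methylbut-2-enyl)benzofuran-3-carbaldehyde
Product: 20 ebenfuran III, 2-(2,4-dihydroxyphenyl)-4-hydroxy-6-methoxy-5-(3-methylbut-2-enyl)benzofuran-3-carbaldehyde
Conditions: 3 M aq HCl, THF, 40 °C
Reagents that add atoms: none
Why: Acid hydrolysis of aryl MOM acetals is routine for prenylated phenols, the C4 hydroxyl is tied to the formyl oxygen by a hydrogen bond that lowers its tendency to add to the prenyl alkene, and the alcohol-free medium prevents mixed acetal formation between the formyl group and the new 2'-hydroxyl.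

Compound list
1 | 4-bromoresorcinol (4-bromobenzene-1,3-diol) | Oc1ccc(Br)c(O)c1 | starting material
2 | 1-bromo-2,4-bis(methoxymethoxy)benzene | COCOc1ccc(Br)c(OCOC)c1 | intermediate
3 | methyl furan-3-carboxylate | COC(=O)c1ccoc1 | starting material
4 | acetic anhydride | CC(=O)OC(C)=O | starting material
5 | methyl 5-acetylfuran-3-carboxylate | COC(=O)c1coc(C(C)=O)c1 | intermediate
6 | methyl 5-acetyl-2-[2,4-bis(methoxymethoxy)phenyl]furan-3-carboxylate | COC(=O)c1cc(C(C)=O)oc1-c1ccc(OCOC)cc1OCOC | intermediate
7 | methyl 2-[2,4-bis(methoxymethoxy)phenyl]-5-(4,4,4-trifluoro-3-oxobutanoyl)furan-3-carboxylate (carried crude) | COC(=O)c1cc(C(=O)CC(=O)C(F)(F)F)oc1-c1ccc(OCOC)cc1OCOC | intermediate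
8 | methyl 2-[2,4-bis(methoxymethoxy)phenyl]-5-(2-diazoacetyl)furan-3-carboxylate | COC(=O)c1cc(C(=O)C=[N+]=[N-])oc1-c1ccc(OCOC)cc1OCOC | intermediate
9 | chloroacetaldehyde dimethyl acetal (2-chloro-1,1-dimethoxyethane) | COC(CCl)OC | starting material
10 | prenyl bromide (1-bromo-3-methylbut-2-ene) | CC(C)=CCBr | starting material
11 | lithium methoxyacetylide (forms in the flask) | COC#C[Li] | intermediate
12 | 1-methoxy-5-methylhex-4-en-1-yne | COC#CCC=C(C)C | intermediate
13 | furylketene, methyl 2-[2,4-bis(methoxymethoxy)phenyl]-5-(2-oxoethenyl)furan-3-carboxylate (forms in the flask) | COC(=O)c1cc(C=C=O)oc1-c1ccc(OCOC)cc1OCOC | intermediate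
14 | cyclobutenone, methyl 2-[2,4-bis(methoxymethoxy)phenyl]-5-[2-methoxy-3-(3-methylbut-2-enyl)-4-oxocyclobut-2-en-1-yl]furan-3-carboxylate (racemic, forms in the flask) | COC(=O)c1cc(C2C(=O)C(CC=C(C)C)=C2OC)oc1-c1ccc(OCOC)cc1OCOC | intermediate
15 | dienylketene, methyl 2-[2,4-bis(methoxymethoxy)phenyl]-5-[(1E)-2-methoxy-6-methyl-3-(oxomethylidene)hepta-1,5-dien-1-yl]furan-3-carboxylate (forms in the flask) | COC(=O)c1cc(/C=C(/OC)C(CC=C(C)C)=C=O)oc1-c1ccc(OCOC)cc1OCOC | intermediate
16 | cyclohexadienone, methyl 2-[2,4-bis(methoxymethoxy)phenyl]-6-methoxy-5-(3-methylbut-2-enyl)-4-oxo-3a,4-dihydrobenzofuran-3-carboxylate (racemic, forms in the flask) | COC(=O)C1=C(c3ccc(OCOC)cc3OCOC)OC2=CC(OC)=C(CC=C(C)C)C(=O)C12 | intermediate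
17 | methyl 2-[2,4-bis(methoxymethoxy)phenyl]-4-hydroxy-6-methoxy-5-(3-methylbut-2-enyl)benzofuran-3-carboxylate | COC(=O)c1c(-c2ccc(OCOC)cc2OCOC)oc2cc(OC)c(CC=C(C)C)c(O)c12 | intermediate
18 | 2-[2,4-bis(methoxymethoxy)phenyl]-3-(hydroxymethyl)-6-methoxy-5-(3-methylbut-2-enyl)benzofuran-4-ol | OCc1c(-c2ccc(OCOC)cc2OCOC)oc2cc(OC)c(CC=C(C)C)c(O)c12 | intermediate
19 | 2-[2,4-bis(methoxymethoxy)phenyl]-4-hydroxy-6-methoxy-5-(3-methylbut-2-enyl)benzofuran-3-carbaldehyde | O=Cc1c(-c2ccc(OCOC)cc2OCOC)oc2cc(OC)c(CC=C(C)C)c(O)c12 | intermediate
20 | ebenfuran III, 2-(2,4-dihydroxyphenyl)-4-hydroxy-6-methoxy-5-(3-methylbut-2-enyl)benzofuran-3-carbaldehyde | COc1cc2oc(-c3ccc(O)cc3O)c(C=O)c2c(O)c1CC=C(C)C | target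

Total step count: 9.
Longest linear sequence: 7 steps (1 or 2, then 3, 4, 6, 7, 8, 9).

Steps most likely to fail

Step 6. The photogenerated ketene may be captured inefficiently. The arylfuran chromophore and the growing product can screen the light. The ketene can dimerise or acylate the product phenol, and the cascade can stall before the six-electron closure.
Fallback, setting out from 8 and returning at 17: the ketene is made without light and the cascade is split into stages.
- A PhCO2Ag-catalysed Wolff rearrangement of 8 in aqueous THF with Et3N (Arndt–Eistert homologation) should give methyl 5-(carboxymethyl)-2-[2,4-bis(methoxymethoxy)phenyl]furan-3-carboxylate F1.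
- 1-Chloro-N,N,2-trimethylprop-1-en-1-amine converts it under neutral conditions into methyl 5-(2-chloro-2-oxoethyl)-2-[2,4-bis(methoxymethoxy)phenyl]furan-3-carboxylate F2.
- Slow addition of Et3N to F2 and excess 12 in CH2Cl2 releases 13 by dehydrochlorination.
- Cyclobutenone 14 is then isolated and heated in toluene at 110 °C, where it should pass through 15 and 16 to 17.

Step 3. Oxidative addition of the hindered, electron-rich bromide to zerovalent palladium may be slow, and the C2 site is crowded. Hydrodebromination, homocoupling or arylation next to the ketone could then overtake the C–H arylation.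
Fallback, setting out from 2 and 4 and returning at 6: the bond is made by cross-coupling of two prefunctionalised partners.
- Miyaura borylation of 2 (B2pin2, PdCl2(dppf), KOAc, dioxane, 90 °C) should give 2-[2,4-bis(methoxymethoxy)phenyl]-4,4,5,5-tetramethyl-1,3,2-dioxaborolane F3.
- Purchased methyl 2-bromofuran-3-carboxylate F4 is acetylated at C5 with 4 and BF3·OEt2, as in step 2, to give methyl 5-acetyl-2-bromofuran-3-carboxylate F5.
- Suzuki–Miyaura coupling of F3 with the doubly activated bromide F5 (Pd(PPh3)4, K3PO4, dioxane–H2O, 80 °C) should give 6.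

Step 9. Acid-promoted cyclisation of the prenyl chain onto the C4 hydroxyl, or hydration of the alkene, may compete with cleavage of the acetals.
Fallback, setting out from 19 and returning at 20: Brønsted acid is avoided by exchanging the acetals for silyl ethers.
- Me3SiOTf and 2,2'-bipyridyl in MeCN at 0 °C convert aryl MOM ethers into aryl trimethylsilyl ethers, and the methoxymethyl group is carried off on the bipyridyl nitrogen.
- With excess reagent the C4 hydroxyl is silylated as well, which should give 6-methoxy-5-(3-methylbut-2-enyl)-4-(trimethylsilyloxy)-2-[2,4-bis(trimethylsilyloxy)phenyl]benzofuran-3-carbaldehyde F6.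
- Addition of water then hydrolyses the three silyl ethers at neutral pH to 20.

Further compounds
F1 | step 6 | methyl 5-(carboxymethyl)-2-[2,4-bis(methoxymethoxy)phenyl]furan-3-carboxylate | COC(=O)c1cc(CC(=O)O)oc1-c1ccc(OCOC)cc1OCOC
F2 | step 6 | methyl 5-(2-chloro-2-oxoethyl)-2-[2,4-bis(methoxymethoxy)phenyl]furan-3-carboxylate | COC(=O)c1cc(CC(=O)Cl)oc1-c1ccc(OCOC)cc1OCOC
F3 | step 3 | 2-[2,4-bis(methoxymethoxy)phenyl]-4,4,5,5-tetramethyl-1,3,2-dioxaborolane | COCOc1ccc(B2OC(C)(C)C(C)(C)O2)c(OCOC)c1
F4 | step 3 | methyl 2-bromofuran-3-carboxylate (purchased) | COC(=O)c1ccoc1Br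
F5 | step 3 | methyl 5-acetyl-2-bromofuran-3-carboxylate | COC(=O)c1cc(C(C)=O)oc1Br
F6 | step 9 | 6-methoxy-5-(3-methylbut-2-enyl)-4-(trimethylsilyloxy)-2-[2,4-bis(trimethylsilyloxy)phenyl]benzofuran-3-carbaldehyde | COc1cc2oc(-c3ccc(O[Si](C)(C)C)cc3O[Si](C)(C)C)c(C=O)c2c(O[Si](C)(C)C)c1CC=C(C)C
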